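- Per molar per minute is the unit I reckon in, since a rate with starting material and coupling partner both first order needs a constant in it.

| flask | starting material | coupling partner | free catalyst | time |
|---|---|---|---|---|
| Sunday's | 0.0500 M | 0.100 M | 0.00100 M |  |
| Monday's | 0.0200 M | 0.0700 M | 0.00100 M |  |
| Tuesday's | 0.0500 M | 0.100 M | 0.00200 M |  |
| Wednesday's | 0.0250 M | 0.100 M | 0.00100 M |  |
| Thursday's | 0.0110 M | 0.100 M | 0.00100 M | 5.7 min |

- Sunday's run (time / min: [target] / M): 1.1: 0.01489; 2.3: 0.02461; 3.4: 0.02986; 4.6: 0.03366; 5.7: 0.03536
- Monday's run (time / min: [target] / M): 1.1: 0.00486; 2.3: 0.00846; 3.4: 0.01049; 4.6: 0.01175; 5.7: 0.01345
- Tuesday's run (time / min: [target] / M): 1.1: 0.02004; 2.3: 0.03005; 3.4: 0.03479; 4.6: 0.03763; 5.7: 0.03914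
- Wednesday's run (time / min: [target] / M): 1.1: 0.00788; 2.3: 0.01314; 3.4: 0.01574; 4.6: 0.01749; 5.7: 0.01861

(standard deviation of a reading: 2 × 10⁻⁴ M)

- Overall: starting material + coupling partner -> target, with free catalyst as catalyst.
- Constant volume, constant temperature.
- An order is taken over about fifteen percent of the charge, up and down.

* order of the initial rate in [starting material], near the charge of the Sunday's run, the rate being that where two percent of its starting material are target (one fixed amount of target, the same in the runs compared)
* order of the initial rate in [free catalyst], near the charge of the Sunday's run, the rate being that where two percent of its starting material are target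
* target in the Thursday's run at 5.7 min, as a share of the starting material charged

- Sunday's run gives 3.47 /M/min for the opening clock κ: the natural log of starting material charged over starting material left at the first reading, divided by that time and by the mean partner concentration up to it.
- Wednesday's run, with half of Sunday's starting material, reads 3.58 /M/min, so my order in starting material, read from these two first readings, is 0.955.
- Tuesday's run, with twice Sunday's charge of free catalyst, reads 5.17 /M/min, so my order in free catalyst, again a reading, is 0.575. If free catalyst pairs up in a fast balance, the rate follows what stays free, and that order falls toward 0.5 as pairs come to dominate.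
- Thursday's run has Sunday's charges of partner and free catalyst, so I carry κ over. With the main step and partner held at its charge (the pseudo-first-order picture), I reckon 86.2% of the starting material turned at 5.7 min.
- Adding partner use lowers the mean partner concentration, and the share falls to 84.8%.
- Adding the late bend, I take the same clock over the whole of Wednesday's run, which reads 2.64 /M/min, lower than its opening value. For Thursday's run that gives target at 76.2% of the starting material charged, the share I commit to.
- The forecast says order 0.91 (0.78 to 1.03) in starting material, order 0.65 (0.52 to 0.8) in free catalyst, and target at 77% (74% to 80%) in Thursday's run. It reads the bend as “the catalyst is probably dying or being inhibited”, and its catalyst order stands above mine.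
- The simulation gives 1.0 in starting material, 0.51 in catalyst, and 76.9% of target in Thursday's run, so the forecast's catalyst order is too high.

    2 free catalyst ⇌ catalyst dimer, settled at all times (4650 /M)
    free catalyst + starting material + coupling partner → target + free catalyst (11520 /M²/min)
    target → decomposed product (0.02976 /min)
    starting material + coupling partner → target (0.4716 /M/min)

- My opening clock, carried to Thursday's run with partner use, gave 84.8%. Thursday's run without the loss of target to decomposed product gives 86.0%, and with that loss 76.9%, so that loss takes 9.1 percentage points there. Monday's run has Sunday's charge of free catalyst, and Sunday's clock at Monday's mean partner concentration up to that point puts target at a quarter of Monday's starting material at 1.23 min, where Monday's run gives 1.19 min.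

The earlier runs and the new flask stem from a simulated flask from invented constants, and the scatter is random.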